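## Retrosynthetic overview

1. Exotimarin F is cut at the ester C–O bond into a free (E)-o-hydroxycinnamic acid and the oxirane (R)-meranzin. They are joined by acid-catalysed opening at the CMe2 carbon followed by a 1,2-acyl shift, so the C–O bond at the stereocentre is never broken.
2. (R)-Meranzin comes from achiral osthole by Shi epoxidation, which sets the first stereocentre.
3. The acid comes from a methyl ketone by Wittig methylenation. The ketone comes from an aryl aldehyde and hydroxyacetone by an amino-acid-catalysed syn-aldol reaction that sets both diol stereocentres.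
4. The aryl aldehyde comes from 2-hydroxy-4-methoxybenzaldehyde by Wittig olefination (E-cinnamate), ortho-formylation and O-silylation.
5. Rings: none is built. The coumarin arrives in osthole and the arene in the benzaldehyde; the only ring formed is the oxirane (step 1), which is opened again in step 8.

Assumption: the facial senses of the two known catalysts are taken from their closest analogues (D-fructose-derived Shi ketone gives the (R)-oxirane of a prenyl arene; the D-amino acid gives the mirror image of the L-series syn adduct). If either sense proved opposite, the enantiomeric catalyst would be used.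

## Route

Step 1
Reactants: 1 osthole (7-methoxy-8-(3-methylbut-2-en-1-yl)-2H-chromen-2-one)
Product: 2 (R)-meranzin, 8-{[(2R)-3,3-dimethyloxiran-2-yl]methyl}-7-methoxy-2H-chromen-2-one
Conditions: 1,2:4,5-di-O-isopropylidene-β-D-erythro-2,3-hexodiulo-2,6-pyranose (30 mol%), KHSO5 (as 2KHSO5·KHSO4·K2SO4), K2CO3, Bu4NHSO4 (cat.), MeCN/CH2(OMe)2/aq. Na2B4O7 buffer (pH 10.5), 0 °C
Reagents that add atoms: potassium peroxymonosulfate KHSO5, [K+].[O-]S(=O)(=O)OO
Why: Shi asymmetric epoxidation, in which the chiral dioxirane formed from the ketone transfers oxygen to the electron-rich trisubstituted prenyl alkene through a spiro transition state on the face that gives the (R)-oxirane, while the electron-poor coumarin C3=C4 bond is inert; this sets C2''.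

Step 2
Reactants: 3 2-hydroxy-4-methoxybenzaldehyde
Product: 4 methyl (2E)-3-(2-hydroxy-4-methoxyphenyl)prop-2-enoate
Conditions: Ph3P=CHCO2Me, toluene, rt, dark
Reagents that add atoms: methyl (triphenylphosphoranylidene)acetate, COC(=O)C=P(c1ccccc1)(c1ccccc1)c1ccccc1
Why: Wittig olefination with a stabilised ylide gives the E-cinnamate, and working at room temperature in the dark keeps the minor Z isomer (which would lactonise to 7-methoxycoumarin) small and separable.

Step 3
Reactants: 4 methyl (2E)-3-(2-hydroxy-4-methoxyphenyl)prop-2-enoate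
Product: 6 methyl (2E)-3-(3-formyl-2-hydroxy-4-methoxyphenyl)prop-2-enoate, via hydroxymethyl phenol 5 (not isolated)
Conditions: MgCl2, Et3N, (CH2O)n, MeCN, reflux; aq. HCl work-up
Reagents that add atoms: paraformaldehyde (as formaldehyde), C=O
Why: Casnati–Skattebøl ortho-formylation, in which the magnesium phenoxide delivers formaldehyde to the only free ortho position (between OH and OMe) and the resulting benzylic alkoxide is oxidised by a second formaldehyde through an Oppenauer-type hydride transfer.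

Step 4
Reactants: 6 methyl (2E)-3-(3-formyl-2-hydroxy-4-methoxyphenyl)prop-2-enoate
Product: 7 methyl (2E)-3-{2-[(tert-butyldimethylsilyl)oxy]-3-formyl-4-methoxyphenyl}prop-2-enoate
Conditions: TBSCl, imidazole, DMAP (cat.), DMF, rt
Reagents that add atoms: tert-butyldimethylsilyl chloride, CC(C)(C)[Si](C)(C)Cl
Why: Silyl ether formation (Corey protocol) masks the phenol so that in step 5 it can neither trap the primary-amine catalyst as a salicylaldimine nor close onto the new ketone as a cyclic hemiketal.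

Step 5
Reactants: 7 methyl (2E)-3-{2-[(tert-butyldimethylsilyl)oxy]-3-formyl-4-methoxyphenyl}prop-2-enoate; 8 hydroxyacetone
Product: 9 methyl (2E)-3-{2-[(tert-butyldimethylsilyl)oxy]-3-[(1R,2S)-1,2-dihydroxy-3-oxobutyl]-4-methoxyphenyl}prop-2-enoate
Conditions: O-tert-butyl-D-threonine (20 mol%), hydroxyacetone in tenfold excess, NMP, 4 °C → rt, 72 h
Reagents that add atoms: none
Why: Primary-amino-acid-catalysed direct syn-aldol reaction (enamine catalysis), an addition in which all atoms of both partners end up in the product; the catalyst forms the hydrogen-bonded Z-enamine of hydroxyacetone at its hydroxylated carbon and its carboxylic acid guides that enamine to the Si face of the aldehyde, so both diol stereocentres are set as the syn (1R,2S) pair by the D-configured catalyst.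

Step 6
Reactants: 9 methyl (2E)-3-{2-[(tert-butyldimethylsilyl)oxy]-3-[(1R,2S)-1,2-dihydroxy-3-oxobutyl]-4-methoxyphenyl}prop-2-enoate
Product: 12 methyl (2E)-3-{2-[(tert-butyldimethylsilyl)oxy]-3-[(1R,2R)-1,2-dihydroxy-3-methylbut-3-en-1-yl]-4-methoxyphenyl}prop-2-enoate, via bis-TMS ketone 10 (not isolated), via bis-TMS alkene 11 (not isolated)
Conditions: TMSCl, Et3N, CH2Cl2, 0 °C; filter, evaporate; Ph3PCH3Br/KOtBu (gives Ph3P=CH2, 1.5 equiv), THF, −78 → 0 °C; citric acid (cat.), MeOH, rt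
Reagents that add atoms: methyltriphenylphosphonium bromide, C[P+](c1ccccc1)(c1ccccc1)c1ccccc1.[Br-] (the CH2 carbon); chlorotrimethylsilane, C[Si](C)(C)Cl (stays only in 10 and 11)
Why: Wittig methylenation of the methyl ketone on the transiently bis-silylated diol (no free alkoxide, hence no retro-aldol) turns C=O into the isopropenyl C=CH2 without touching either stereocentre, the change from (2S) to (2R) being only a change of CIP priority, and mild acidic methanolysis then removes only the two TMS ethers.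

Step 7
Reactants: 12 methyl (2E)-3-{2-[(tert-butyldimethylsilyl)oxy]-3-[(1R,2R)-1,2-dihydroxy-3-methylbut-3-en-1-yl]-4-methoxyphenyl}prop-2-enoate
Product: 14 (2E)-3-{3-[(1R,2R)-1,2-dihydroxy-3-methylbut-3-en-1-yl]-2-hydroxy-4-methoxyphenyl}prop-2-enoic acid, via phenol methyl ester 13 (not isolated)
Conditions: LiOH, THF/MeOH/H2O, rt → 40 °C, dark; then aq. HCl to pH 4, 0 °C
Reagents that add atoms: lithium hydroxide, [Li+].[OH-] (supplies the carboxyl oxygen)
Why: Saponification, in which hydroxide first cleaves the base-labile aryl silyl ether and then hydrolyses the methyl ester by acyl–oxygen cleavage, the E geometry being safe because the only route to the coumarin is photochemical E→Z isomerisation.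

Step 8
Reactants: 14 (2E)-3-{3-[(1R,2R)-1,2-dihydroxy-3-methylbut-3-en-1-yl]-2-hydroxy-4-methoxyphenyl}prop-2-enoic acid; 2 (R)-meranzin
Product: 16 exotimarin F, (2R)-3-hydroxy-1-(7-methoxy-2-oxo-2H-chromen-8-yl)-3-methylbutan-2-yl (2E)-3-{3-[(1R,2R)-1,2-dihydroxy-3-methylbut-3-en-1-yl]-2-hydroxy-4-methoxyphenyl}prop-2-enoate, via tertiary ester 15 (not isolated)
Conditions: (R)-3,3′-bis(2,4,6-triisopropylphenyl)-1,1′-binaphthyl-2,2′-diyl hydrogen phosphate (5 mol%), oxirane in 1.3-fold excess, 4 Å MS, CHCl3, rt → 40 °C, dark; then DBU (0.3 equiv), 40 °C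
Reagents that add atoms: none
Why: Proposed new method: a phosphoric-acid-catalysed, regioselective carboxylic-acid opening of an enantioenriched 2,2-dimethyl-3-alkyloxirane used as a protecting-group-free fragment coupling, followed in the same flask by a base-triggered 1,2 O→O acyl shift; the bulky phosphoric acid and the carboxyl group of 14 form a hydrogen-bonded heterodimer that protonates the oxirane oxygen while delivering the carboxyl oxygen to the more substituted, cation-stabilising CMe2 carbon (loose SN2, Markovnikov), so the C2''–O bond set in step 1 is never broken and stays (R); the hindered tertiary ester 15 then passes its acyl group through a five-membered orthoester anion to the neighbouring secondary hydroxyl, the thermodynamically preferred site, to give 16, while the phenol and diol hydroxyls of 14 are not activated by the heterodimer; the closest known reaction types are the chiral-phosphoric-acid-catalysed ring-opening of meso-epoxides by carboxylic acids through acid–acid heterodimers and base-mediated acyl migration in vicinal diol monoesters.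

## Compound list

1 | osthole, 7-methoxy-8-(3-methylbut-2-en-1-yl)-2H-chromen-2-one | COc1ccc2ccc(=O)oc2c1CC=C(C)C | starting material
2 | (R)-meranzin, 8-{[(2R)-3,3-dimethyloxiran-2-yl]methyl}-7-methoxy-2H-chromen-2-one | COc1ccc2ccc(=O)oc2c1C[C@H]1OC1(C)C | intermediate
3 | 2-hydroxy-4-methoxybenzaldehyde | COc1ccc(C=O)c(O)c1 | starting material
4 | methyl (2E)-3-(2-hydroxy-4-methoxyphenyl)prop-2-enoate | COC(=O)/C=C/c1ccc(OC)cc1O | intermediate
5 | methyl (2E)-3-[2-hydroxy-3-(hydroxymethyl)-4-methoxyphenyl]prop-2-enoate (present as its magnesium salt) | COC(=O)/C=C/c1ccc(OC)c(CO)c1O | intermediate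
6 | methyl (2E)-3-(3-formyl-2-hydroxy-4-methoxyphenyl)prop-2-enoate | COC(=O)/C=C/c1ccc(OC)c(C=O)c1O | intermediate
7 | methyl (2E)-3-{2-[(tert-butyldimethylsilyl)oxy]-3-formyl-4-methoxyphenyl}prop-2-enoate | COC(=O)/C=C/c1ccc(OC)c(C=O)c1O[Si](C)(C)C(C)(C)C | intermediate
8 | hydroxyacetone, 1-hydroxypropan-2-one | CC(=O)CO | starting material
9 | methyl (2E)-3-{2-[(tert-butyldimethylsilyl)oxy]-3-[(1R,2S)-1,2-dihydroxy-3-oxobutyl]-4-methoxyphenyl}prop-2-enoate | CC(=O)[C@@H](O)[C@H](O)c1c(OC)ccc(/C=C/C(=O)OC)c1O[Si](C)(C)C(C)(C)C | intermediate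
10 | methyl (2E)-3-{2-[(tert-butyldimethylsilyl)oxy]-4-methoxy-3-[(1R,2S)-3-oxo-1,2-bis(trimethylsilyloxy)butyl]phenyl}prop-2-enoate | CC(=O)[C@@H](O[Si](C)(C)C)[C@H](O[Si](C)(C)C)c1c(OC)ccc(/C=C/C(=O)OC)c1O[Si](C)(C)C(C)(C)C | intermediate
11 | methyl (2E)-3-{2-[(tert-butyldimethylsilyl)oxy]-4-methoxy-3-[(1R,2R)-3-methyl-1,2-bis(trimethylsilyloxy)but-3-en-1-yl]phenyl}prop-2-enoate | C=C(C)[C@@H](O[Si](C)(C)C)[C@H](O[Si](C)(C)C)c1c(OC)ccc(/C=C/C(=O)OC)c1O[Si](C)(C)C(C)(C)C | intermediate
12 | methyl (2E)-3-{2-[(tert-butyldimethylsilyl)oxy]-3-[(1R,2R)-1,2-dihydroxy-3-methylbut-3-en-1-yl]-4-methoxyphenyl}prop-2-enoate | C=C(C)[C@@H](O)[C@H](O)c1c(OC)ccc(/C=C/C(=O)OC)c1O[Si](C)(C)C(C)(C)C | intermediate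
13 | methyl (2E)-3-{3-[(1R,2R)-1,2-dihydroxy-3-methylbut-3-en-1-yl]-2-hydroxy-4-methoxyphenyl}prop-2-enoate | C=C(C)[C@@H](O)[C@H](O)c1c(OC)ccc(/C=C/C(=O)OC)c1O | intermediate
14 | (2E)-3-{3-[(1R,2R)-1,2-dihydroxy-3-methylbut-3-en-1-yl]-2-hydroxy-4-methoxyphenyl}prop-2-enoic acid | C=C(C)[C@@H](O)[C@H](O)c1c(OC)ccc(/C=C/C(=O)O)c1O | intermediate
15 | (3R)-3-hydroxy-4-(7-methoxy-2-oxo-2H-chromen-8-yl)-2-methylbutan-2-yl (2E)-3-{3-[(1R,2R)-1,2-dihydroxy-3-methylbut-3-en-1-yl]-2-hydroxy-4-methoxyphenyl}prop-2-enoate | C=C(C)[C@@H](O)[C@H](O)c1c(OC)ccc(/C=C/C(=O)OC(C)(C)[C@H](O)Cc2c(OC)ccc3ccc(=O)oc23)c1O | intermediate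
16 | exotimarin F, (2R)-3-hydroxy-1-(7-methoxy-2-oxo-2H-chromen-8-yl)-3-methylbutan-2-yl (2E)-3-{3-[(1R,2R)-1,2-dihydroxy-3-methylbut-3-en-1-yl]-2-hydroxy-4-methoxyphenyl}prop-2-enoate | C=C(C)[C@@H](O)[C@H](O)c1c(OC)ccc(/C=C/C(=O)O[C@H](Cc2c(OC)ccc3ccc(=O)oc23)C(C)(C)O)c1O | target

## Step count and risks

Total step count: 8 (step 1 for the oxirane, steps 2–7 for the acid, step 8 for the union). Longest linear sequence: 7 (steps 2–8, from 2-hydroxy-4-methoxybenzaldehyde).

The three steps most likely to fail: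

**Step 8 (the proposed new coupling).** The oxirane may rearrange to the Meinwald ketone, or the o-hydroxybenzylic diol of 14 may ionise. The carboxylate may also attack the secondary carbon and give the C2'' epimer, or the acyl shift may stall. The fallback uses only known chemistry; it sets out from 2 and 14 and comes back to the route at 16. Compound 2 is hydrolysed (dilute HClO4, THF/H2O, 0 °C; water enters at the tertiary carbon, C2'' untouched) to 8-[(2R)-2,3-dihydroxy-3-methylbutyl]-7-methoxy-2H-chromen-2-one F7. Compound 14 is persilylated (TBSOTf, 2,6-lutidine, CH2Cl2) to tert-butyldimethylsilyl (2E)-3-{3-[(1R,2R)-1,2-bis(tert-butyldimethylsilyloxy)-3-methylbut-3-en-1-yl]-2-[(tert-butyldimethylsilyl)oxy]-4-methoxyphenyl}prop-2-enoate F8. The silyl ester alone is then cleaved (AcOH/THF/H2O, rt) to (2E)-3-{3-[(1R,2R)-1,2-bis(tert-butyldimethylsilyloxy)-3-methylbut-3-en-1-yl]-2-[(tert-butyldimethylsilyl)oxy]-4-methoxyphenyl}prop-2-enoic acid F9. Yamaguchi esterification (2,4,6-trichlorobenzoyl chloride, Et3N, then F7 and DMAP, toluene) acylates only the secondary hydroxyl of the diol and gives (2R)-3-hydroxy-1-(7-methoxy-2-oxo-2H-chromen-8-yl)-3-methylbutan-2-yl (2E)-3-{3-[(1R,2R)-1,2-bis(tert-butyldimethylsilyloxy)-3-methylbut-3-en-1-yl]-2-[(tert-butyldimethylsilyl)oxy]-4-methoxyphenyl}prop-2-enoate F10. Finally HF·pyridine (THF/pyridine, 0 °C → rt) removes the three silyl groups to give 16.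

**Step 5 (aldol on a hindered, electron-rich, di-ortho-substituted aldehyde).** Conversion or syn selectivity may be poor. The fallback sets out from 7, bypasses 9–11 and comes back at 12. Me2C=CHMgBr (THF, −78 °C) adds to the aldehyde only and gives racemic methyl (2E)-3-{2-[(tert-butyldimethylsilyl)oxy]-3-(1-hydroxy-3-methylbut-2-en-1-yl)-4-methoxyphenyl}prop-2-enoate F1. MnO2 (CH2Cl2) oxidises it to methyl (2E)-3-{2-[(tert-butyldimethylsilyl)oxy]-4-methoxy-3-(3-methylbut-2-enoyl)phenyl}prop-2-enoate F2. Corey–Bakshi–Shibata reduction ((R)-2-methyl-CBS-oxazaborolidine, catecholborane, toluene, −78 °C, aryl as the large group) gives methyl (2E)-3-{2-[(tert-butyldimethylsilyl)oxy]-3-[(1S)-1-hydroxy-3-methylbut-2-en-1-yl]-4-methoxyphenyl}prop-2-enoate F3. The hydroxyl-directed Schenck ene reaction with singlet oxygen (O2, tetraphenylporphyrin, visible light, CH2Cl2, −20 °C) is threo-selective through allylic 1,3-strain and hydrogen bonding to the carbinol, and it gives methyl (2E)-3-{2-[(tert-butyldimethylsilyl)oxy]-3-[(1R,2R)-2-hydroperoxy-1-hydroxy-3-methylbut-3-en-1-yl]-4-methoxyphenyl}prop-2-enoate F4. PPh3 then reduces the hydroperoxide to 12.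

**Step 6 (methylenation behind transient silyl protection).** The TMS ethers may be lost, the α-centre may epimerise, or the ylide may attack the cinnamate. The fallback sets out from 9 and comes back at 12. 2,2-Dimethoxypropane and pyridinium p-toluenesulfonate in acetone lock the diol as the trans-acetonide, methyl (2E)-3-{3-[(4R,5S)-5-acetyl-2,2-dimethyl-1,3-dioxolan-4-yl]-2-[(tert-butyldimethylsilyl)oxy]-4-methoxyphenyl}prop-2-enoate F5. The non-basic titanium methylidene from Cp2Ti(μ-CH2)(μ-Cl)AlMe2 (THF/pyridine, −40 → 0 °C; ketone reacts before ester) gives methyl (2E)-3-{2-[(tert-butyldimethylsilyl)oxy]-3-[(4R,5R)-2,2-dimethyl-5-(prop-1-en-2-yl)-1,3-dioxolan-4-yl]-4-methoxyphenyl}prop-2-enoate F6. 80% aq. AcOH at 40 °C then removes the acetonide, leaves the aryl silyl ether, and gives 12.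

Further compounds
F1 | step 5 | methyl (2E)-3-{2-[(tert-butyldimethylsilyl)oxy]-3-(1-hydroxy-3-methylbut-2-en-1-yl)-4-methoxyphenyl}prop-2-enoate (racemic) | CC(C)=CC(O)c1c(OC)ccc(/C=C/C(=O)OC)c1O[Si](C)(C)C(C)(C)C
F2 | step 5 | methyl (2E)-3-{2-[(tert-butyldimethylsilyl)oxy]-4-methoxy-3-(3-methylbut-2-enoyl)phenyl}prop-2-enoate | CC(C)=CC(=O)c1c(OC)ccc(/C=C/C(=O)OC)c1O[Si](C)(C)C(C)(C)C
F3 | step 5 | methyl (2E)-3-{2-[(tert-butyldimethylsilyl)oxy]-3-[(1S)-1-hydroxy-3-methylbut-2-en-1-yl]-4-methoxyphenyl}prop-2-enoate | CC(C)=C[C@H](O)c1c(OC)ccc(/C=C/C(=O)OC)c1O[Si](C)(C)C(C)(C)C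
F4 | step 5 | methyl (2E)-3-{2-[(tert-butyldimethylsilyl)oxy]-3-[(1R,2R)-2-hydroperoxy-1-hydroxy-3-methylbut-3-en-1-yl]-4-methoxyphenyl}prop-2-enoate | C=C(C)[C@@H](OO)[C@H](O)c1c(OC)ccc(/C=C/C(=O)OC)c1O[Si](C)(C)C(C)(C)C
F5 | step 6 | methyl (2E)-3-{3-[(4R,5S)-5-acetyl-2,2-dimethyl-1,3-dioxolan-4-yl]-2-[(tert-butyldimethylsilyl)oxy]-4-methoxyphenyl}prop-2-enoate | CC(=O)[C@H]1OC(C)(C)O[C@@H]1c1c(OC)ccc(/C=C/C(=O)OC)c1O[Si](C)(C)C(C)(C)C
F6 | step 6 | methyl (2E)-3-{2-[(tert-butyldimethylsilyl)oxy]-3-[(4R,5R)-2,2-dimethyl-5-(prop-1-en-2-yl)-1,3-dioxolan-4-yl]-4-methoxyphenyl}prop-2-enoate | C=C(C)[C@H]1OC(C)(C)O[C@@H]1c1c(OC)ccc(/C=C/C(=O)OC)c1O[Si](C)(C)C(C)(C)C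
F7 | step 8 | (R)-meranzin hydrate, 8-[(2R)-2,3-dihydroxy-3-methylbutyl]-7-methoxy-2H-chromen-2-one | COc1ccc2ccc(=O)oc2c1C[C@@H](O)C(C)(C)O
F8 | step 8 | tert-butyldimethylsilyl (2E)-3-{3-[(1R,2R)-1,2-bis(tert-butyldimethylsilyloxy)-3-methylbut-3-en-1-yl]-2-[(tert-butyldimethylsilyl)oxy]-4-methoxyphenyl}prop-2-enoate | C=C(C)[C@@H](O[Si](C)(C)C(C)(C)C)[C@H](O[Si](C)(C)C(C)(C)C)c1c(OC)ccc(/C=C/C(=O)O[Si](C)(C)C(C)(C)C)c1O[Si](C)(C)C(C)(C)C
F9 | step 8 | (2E)-3-{3-[(1R,2R)-1,2-bis(tert-butyldimethylsilyloxy)-3-methylbut-3-en-1-yl]-2-[(tert-butyldimethylsilyl)oxy]-4-methoxyphenyl}prop-2-enoic acid | C=C(C)[C@@H](O[Si](C)(C)C(C)(C)C)[C@H](O[Si](C)(C)C(C)(C)C)c1c(OC)ccc(/C=C/C(=O)O)c1O[Si](C)(C)C(C)(C)C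
F10 | step 8 | (2R)-3-hydroxy-1-(7-methoxy-2-oxo-2H-chromen-8-yl)-3-methylbutan-2-yl (2E)-3-{3-[(1R,2R)-1,2-bis(tert-butyldimethylsilyloxy)-3-methylbut-3-en-1-yl]-2-[(tert-butyldimethylsilyl)oxy]-4-methoxyphenyl}prop-2-enoate | C=C(C)[C@@H](O[Si](C)(C)C(C)(C)C)[C@H](O[Si](C)(C)C(C)(C)C)c1c(OC)ccc(/C=C/C(=O)O[C@H](Cc2c(OC)ccc3ccc(=O)oc23)C(C)(C)O)c1O[Si](C)(C)C(C)(C)C
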